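Carotenoid numbering is used: ring B (hydroxylated) is C1–C6 with chain C7–C15; primed numbers belong to the half ending in cyclohexadiene ring A. TBS = tert-butyldimethylsilyl.

**Plan**
- Cuts: C15–C15' (sp2–sp2 coupling), then C10=C11 and C8=C9 in each half (Horner–Wadsworth–Emmons, Wittig), then C5–C6 of each ring, back to an acyclic 6-alkynal.
- Enabling feature: in ring B the oxygen-bearing C5 is bonded to C6 of the exocyclic C6=C7 alkene, H on C7 is cis to C5, and the other ring neighbour of C6 is the quaternary C1. This is the pattern left by syn addition of an aldehyde C5–H across a C6≡C7 alkyne (alkyne hydroacylation), and C1 cannot let the alkene migrate.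
- Forward: 2,2-dimethylpent-4-enal → alkynyl acetal aldehyde 6 → both antipodes of one β-silyloxy alkynal. Ring A is closed first (step 7, then enol triflate/methyl); ring B is closed last (step 19, then methyl addition to the C5 ketone).
- Each ylidene acetaldehyde is extended by a stabilised Wittig ylide and an enynyl phosphonate; the halves are joined by hydrozirconation/iodination and hydrozirconation/Pd coupling; desilylation ends the route.
- Stereochemistry: C3 and C3' (opposite spatial sense) come from the two antipodes of B-allyldiisopinocampheylborane; C5 from equatorial methyl delivery anti to the axial C1 methyl; 6E and 6'E from the syn hydroacylation; chain geometry from E-selective olefinations, the E-enynol and syn hydrozirconation.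

Key step: step 19

Step 1
Reactants: 1 2,2-dimethylpent-4-enal
Product: 2 3,3-dimethylhex-5-en-1-yne
Conditions: dimethyl (1-diazo-2-oxopropyl)phosphonate, K2CO3, MeOH, 0 °C to rt
Reagents that add atoms: dimethyl (1-diazo-2-oxopropyl)phosphonate, CC(=O)C(=[N+]=[N-])P(=O)(OC)OC
Why: Ohira–Bestmann homologation (Seyferth–Gilbert reagent formed in the flask, alkylidene carbene 1,2-shift) should turn the non-enolisable neopentyl aldehyde into the terminal alkyne that becomes C6≡C7; the volatile enyne is carried on as a distilled solution.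

Step 2
Reactants: 2 3,3-dimethylhex-5-en-1-yne
Product: 4 7,7-diethoxy-4,4-dimethylhept-1-en-5-yne, via alkynylmagnesium bromide 3 (not isolated)
Conditions: EtMgBr, THF, 45 °C; then HC(OEt)3, toluene, 90 °C
Reagents that add atoms: triethyl orthoformate, CCOC(OCC)OCC
Why: Bodroux–Chichibabin acetal synthesis, in which the alkynyl Grignard reagent displaces one ethoxide of the orthoformate, should install C8 as a base-stable propargylic acetal.

Step 3
Reactants: 4 7,7-diethoxy-4,4-dimethylhept-1-en-5-yne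
Product: 6 6,6-diethoxy-3,3-dimethylhex-4-ynal, via diol 5 (not isolated)
Conditions: OsO4 (2 mol%), NaIO4, 2,6-lutidine, dioxane/H2O, rt
Reagents that add atoms: osmium tetroxide, O=[Os](=O)(=O)=O; sodium periodate (re-oxidant that restores the oxygen), [Na+].[O-]I(=O)(=O)=O
Why: Lemieux–Johnson oxidation should take the terminal alkene far faster than the internal alkyne, and the lutidine buffer keeps the medium neutral for the acetal.

Step 4
Reactants: 6 6,6-diethoxy-3,3-dimethylhex-4-ynal
Product: 8 (4R)-9,9-diethoxy-6,6-dimethylnon-1-en-7-yn-4-ol, via borinate 7 (not isolated)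
Conditions: (+)-B-allyldiisopinocampheylborane (derived from (−)-α-pinene), Et2O, −78 °C; then NaOH, H2O2, 0 °C to rt
Reagents that add atoms: (+)-B-allyldiisopinocampheylborane, C=CCB([C@H]1C[C@H]2C[C@@H]([C@@H]1C)C2(C)C)[C@H]1C[C@H]2C[C@@H]([C@@H]1C)C2(C)C
Why: Brown allylation through a closed chair transition state, in which the (−)-α-pinene-derived borane should deliver allyl to the Re face of the aldehyde and so set the carbinol that becomes C3' (4R here).

Step 5
Reactants: 8 (4R)-9,9-diethoxy-6,6-dimethylnon-1-en-7-yn-4-ol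
Product: 9 tert-butyl{[(4R)-9,9-diethoxy-6,6-dimethylnon-1-en-7-yn-4-yl]oxy}dimethylsilane
Conditions: TBSCl, imidazole, DMF, rt
Reagents that add atoms: tert-butyldimethylsilyl chloride, CC(C)(C)[Si](C)(C)Cl
Why: Standard silylation of a secondary alcohol gives an ether that should survive every later step up to the final fluoride treatment.

Step 6
Reactants: 9 tert-butyl{[(4R)-9,9-diethoxy-6,6-dimethylnon-1-en-7-yn-4-yl]oxy}dimethylsilane
Product: 11 (3S)-3-[(tert-butyldimethylsilyl)oxy]-8,8-diethoxy-5,5-dimethyloct-6-ynal, via diol 10 (not isolated)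
Conditions: OsO4 (2 mol%), NaIO4, 2,6-lutidine, dioxane/H2O, rt
Reagents that add atoms: osmium tetroxide, O=[Os](=O)(=O)=O; sodium periodate (re-oxidant that restores the oxygen), [Na+].[O-]I(=O)(=O)=O
Why: Lemieux–Johnson oxidation as in step 3 should shorten the allyl group to the aldehyde carbon that becomes C5' (the descriptor changes to S only through the priority rules).

Step 7
Reactants: 11 (3S)-3-[(tert-butyldimethylsilyl)oxy]-8,8-diethoxy-5,5-dimethyloct-6-ynal
Product: 12 (2E,5S)-5-[(tert-butyldimethylsilyl)oxy]-2-(2,2-diethoxyethylidene)-3,3-dimethylcyclohexan-1-one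
Conditions: [Rh(nbd)2]BF4 (10 mol%), Ph2PCH2CH2PPh2 (10 mol%), H2 pre-activation then argon, CH2Cl2, rt to 40 °C
Reagents that add atoms: none
Why: Cationic rhodium-catalysed intramolecular alkyne hydroacylation (syn addition of acyl and H, 6-exo-dig) should close ring A and fix the 6'E geometry, as analysed for the antipode in step 19.

Step 8
Reactants: 12 (2E,5S)-5-[(tert-butyldimethylsilyl)oxy]-2-(2,2-diethoxyethylidene)-3,3-dimethylcyclohexan-1-one
Product: 14 (3S,6E)-3-[(tert-butyldimethylsilyl)oxy]-6-(2,2-diethoxyethylidene)-5,5-dimethylcyclohex-1-en-1-yl trifluoromethanesulfonate, via potassium dienolate 13 (not isolated)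
Conditions: KN(SiMe3)2, THF, −78 °C; then PhNTf2, −78 to 0 °C
Reagents that add atoms: N-phenylbis(trifluoromethanesulfonimide), O=S(=O)(N(c1ccccc1)S(=O)(=O)C(F)(F)F)C(F)(F)F
Why: C4' is the only enolisable position, so kinetic deprotonation and O-sulfonylation should give one cross-conjugated dienyl triflate, the silyloxy group being too poor a leaving group to eliminate at −78 °C.

Step 9
Reactants: 14 (3S,6E)-3-[(tert-butyldimethylsilyl)oxy]-6-(2,2-diethoxyethylidene)-5,5-dimethylcyclohex-1-en-1-yl trifluoromethanesulfonate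
Product: 15 tert-butyl{[(1S,4E)-4-(2,2-diethoxyethylidene)-3,5,5-trimethylcyclohex-2-en-1-yl]oxy}dimethylsilane
Conditions: Fe(acac)3 (5 mol%), MeMgBr, THF/N-methylpyrrolidone, −30 to 0 °C
Reagents that add atoms: methylmagnesium bromide, C[Mg]Br
Why: Iron-catalysed Kumada-type coupling of an alkenyl triflate with a methyl Grignard reagent should install the C5' methyl group and complete the C4'=C5'/C6'=C7' diene of ring A without touching acetal or silyl ether.

Step 10
Reactants: 15 tert-butyl{[(1S,4E)-4-(2,2-diethoxyethylidene)-3,5,5-trimethylcyclohex-2-en-1-yl]oxy}dimethylsilane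
Product: 16 (2E)-2-[(4S)-4-[(tert-butyldimethylsilyl)oxy]-2,6,6-trimethylcyclohex-2-en-1-ylidene]acetaldehyde
Conditions: pyridinium p-toluenesulfonate (5 mol%), acetone/H2O, rt
Reagents that add atoms: water, O
Why: Acetal hydrolysis through an oxocarbenium ion conjugated with the diene should proceed under conditions too mild to ionise the allylic silyl ether, and the E-dienal formed cannot undergo oxa-electrocyclisation.

Step 11
Reactants: 16 (2E)-2-[(4S)-4-[(tert-butyldimethylsilyl)oxy]-2,6,6-trimethylcyclohex-2-en-1-ylidene]acetaldehyde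
Product: 17 (2E,4E)-4-[(4S)-4-[(tert-butyldimethylsilyl)oxy]-2,6,6-trimethylcyclohex-2-en-1-ylidene]-2-methylbut-2-enal
Conditions: 2-(triphenylphosphoranylidene)propanal, toluene, 80 °C
Reagents that add atoms: 2-(triphenylphosphoranylidene)propanal, CC(C=O)=P(c1ccccc1)(c1ccccc1)c1ccccc1
Why: Wittig reaction with a stabilised formyl ylide should give the E-trisubstituted C8'=C9' alkene and stop at the less electrophilic, α-branched dienal.

Step 12
Reactants: 18 (2E)-3-methylpent-2-en-4-yn-1-ol
Product: 19 (3E)-5-bromo-3-methylpent-3-en-1-yne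
Conditions: PBr3, Et2O, 0 °C
Reagents that add atoms: phosphorus tribromide, BrP(Br)Br
Why: SN2 bromination of the primary allylic alcohol should keep the E geometry that later becomes C12=C13.

Step 13
Reactants: 19 (3E)-5-bromo-3-methylpent-3-en-1-yne
Product: 20 diethyl [(2E)-3-methylpent-2-en-4-yn-1-yl]phosphonate
Conditions: P(OEt)3, toluene, 100 °C
Reagents that add atoms: triethyl phosphite, CCOP(OCC)OCC
Why: Michaelis–Arbuzov reaction of a primary allylic bromide should give the C11–C15 phosphonate used for both halves.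

Step 14
Reactants: 17 (2E,4E)-4-[(4S)-4-[(tert-butyldimethylsilyl)oxy]-2,6,6-trimethylcyclohex-2-en-1-ylidene]-2-methylbut-2-enal; 20 diethyl [(2E)-3-methylpent-2-en-4-yn-1-yl]phosphonate
Product: 22 tert-butyl{[(1S,4E)-4-[(2E,4E,6E)-3,7-dimethylnona-2,4,6-trien-8-yn-1-ylidene]-3,5,5-trimethylcyclohex-2-en-1-yl]oxy}dimethylsilane, via sodium phosphonate carbanion 21 (not isolated)
Conditions: NaN(SiMe3)2, THF, −78 °C; then 17, −78 to 0 °C
Reagents that add atoms: none
Why: Horner–Wadsworth–Emmons olefination with an allylic phosphonate anion, formed and used cold so that its C12'=C13' geometry is kept, should give the E-C10'=C11' alkene and bring in C11'–C15'.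

Step 15
Reactants: 22 tert-butyl{[(1S,4E)-4-[(2E,4E,6E)-3,7-dimethylnona-2,4,6-trien-8-yn-1-ylidene]-3,5,5-trimethylcyclohex-2-en-1-yl]oxy}dimethylsilane
Product: 24 tert-butyl{[(1S,4E)-4-[(2E,4E,6E,8E)-9-iodo-3,7-dimethylnona-2,4,6,8-tetraen-1-ylidene]-3,5,5-trimethylcyclohex-2-en-1-yl]oxy}dimethylsilane, via alkenylzirconocene 23 (not isolated)
Conditions: Cp2Zr(H)Cl, THF, rt, dark; then I2, −78 °C
Reagents that add atoms: iodine, II
Why: Syn hydrozirconation should place zirconium on the terminal carbon of the only alkyne (the substituted polyene alkenes are inert), and iodinolysis with retention gives the E-C14'=C15' iodide, used at once.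

Step 16
Reactants: 6 6,6-diethoxy-3,3-dimethylhex-4-ynal
Product: 26 (4S)-9,9-diethoxy-6,6-dimethylnon-1-en-7-yn-4-ol, via borinate 25 (not isolated)
Conditions: (−)-B-allyldiisopinocampheylborane (derived from (+)-α-pinene), Et2O, −78 °C; then NaOH, H2O2, 0 °C to rt
Reagents that add atoms: (−)-B-allyldiisopinocampheylborane, C=CCB([C@@H]1C[C@@H]2C[C@H]([C@H]1C)C2(C)C)[C@@H]1C[C@@H]2C[C@H]([C@H]1C)C2(C)C
Why: Brown allylation with the antipodal borane should deliver allyl to the Si face and set the carbinol that becomes C3 of ring B (4S here, 3R in the target after the change in substituent priorities).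

Step 17
Reactants: 26 (4S)-9,9-diethoxy-6,6-dimethylnon-1-en-7-yn-4-ol
Product: 27 tert-butyl{[(4S)-9,9-diethoxy-6,6-dimethylnon-1-en-7-yn-4-yl]oxy}dimethylsilane
Conditions: TBSCl, imidazole, DMF, rt
Reagents that add atoms: tert-butyldimethylsilyl chloride, CC(C)(C)[Si](C)(C)Cl
Why: Standard silylation; the bulky equatorial silyloxy group later helps to define the ring conformation in step 20.

Step 18
Reactants: 27 tert-butyl{[(4S)-9,9-diethoxy-6,6-dimethylnon-1-en-7-yn-4-yl]oxy}dimethylsilane
Product: 29 (3R)-3-[(tert-butyldimethylsilyl)oxy]-8,8-diethoxy-5,5-dimethyloct-6-ynal, via diol 28 (not isolated)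
Conditions: OsO4 (2 mol%), NaIO4, 2,6-lutidine, dioxane/H2O, rt
Reagents that add atoms: osmium tetroxide, O=[Os](=O)(=O)=O; sodium periodate (re-oxidant that restores the oxygen), [Na+].[O-]I(=O)(=O)=O
Why: Lemieux–Johnson oxidation as in step 3 should give the β-silyloxy 6-alkynal whose aldehyde carbon is C5, used without delay.

Step 19
Reactants: 29 (3R)-3-[(tert-butyldimethylsilyl)oxy]-8,8-diethoxy-5,5-dimethyloct-6-ynal
Product: 30 (2E,5R)-5-[(tert-butyldimethylsilyl)oxy]-2-(2,2-diethoxyethylidene)-3,3-dimethylcyclohexan-1-one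
Conditions: [Rh(nbd)2]BF4 (10 mol%), Ph2PCH2CH2PPh2 (10 mol%), H2 pre-activation then argon, CH2Cl2, rt to 40 °C
Reagents that add atoms: none
Why: Monovalent rhodium should insert into the aldehyde C5–H bond to give an acyl rhodium hydride, the tethered C6≡C7 alkyne then undergoes syn hydrometalation (H to C7, Rh to C6) to a seven-membered acyl(alkenyl)rhodacycle, and C5–C6 reductive elimination releases the ketone and the catalyst. The closest known reaction type is the cationic rhodium/diphosphine-catalysed intramolecular hydroacylation of 5- and 6-alkynals to 2-alkylidenecycloalkanones. Ring B is closed in the 6-exo-dig mode, the C5–C6 bond being made by reductive elimination. No sp3 stereocentre is created; the stereochemical element set is the C6=C7 geometry, which is E because acyl and hydrogen add to the same face of the alkyne, so that C8 lies cis to C1 and H cis to C5, while the C3 silyloxy centre is untouched. The step needs exo over endo addition, hydroacylation over decarbonylation and no later alkene migration or E/Z equilibration: the four-atom tether and the gem-dimethyl group at C1 favour the six-membered ring, the chelating diphosphine on the cationic metal disfavours CO extrusion, and the quaternary C1 leaves no hydrogen for migration of the alkene into the ring. The C5 ketone that results is the handle for the diastereoselective methyl addition of step 20.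

Step 20
Reactants: 30 (2E,5R)-5-[(tert-butyldimethylsilyl)oxy]-2-(2,2-diethoxyethylidene)-3,3-dimethylcyclohexan-1-one
Product: 31 (1S,2E,5R)-5-[(tert-butyldimethylsilyl)oxy]-2-(2,2-diethoxyethylidene)-1,3,3-trimethylcyclohexan-1-ol
Conditions: CeCl3 (anhydrous), MeLi, THF, −78 °C
Reagents that add atoms: methyllithium, C[Li]
Why: Organocerium 1,2-addition (weakly basic, so neither enolisation toward the β-silyloxy group nor conjugate addition) to a ring whose C3 silyloxy group is equatorial and whose axial C1 methyl shields one carbonyl face: methyl should enter equatorially, anti to that methyl, and the new C5 hydroxyl is axial and trans to the C3 oxygen (5S).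

Step 21
Reactants: 31 (1S,2E,5R)-5-[(tert-butyldimethylsilyl)oxy]-2-(2,2-diethoxyethylidene)-1,3,3-trimethylcyclohexan-1-ol
Product: 32 (2E)-2-[(2S,4R)-4-[(tert-butyldimethylsilyl)oxy]-2-hydroxy-2,6,6-trimethylcyclohexylidene]acetaldehyde
Conditions: pyridinium p-toluenesulfonate (5 mol%), acetone/H2O, rt
Reagents that add atoms: water, O
Why: Mild hydrolysis of the allylic acetal should unveil the enal; the aldehyde lies trans to the C5 hydroxyl, so no cyclic hemiacetal can form as long as the E geometry is kept.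

Step 22
Reactants: 32 (2E)-2-[(2S,4R)-4-[(tert-butyldimethylsilyl)oxy]-2-hydroxy-2,6,6-trimethylcyclohexylidene]acetaldehyde
Product: 33 (2E,4E)-4-[(2S,4R)-4-[(tert-butyldimethylsilyl)oxy]-2-hydroxy-2,6,6-trimethylcyclohexylidene]-2-methylbut-2-enal
Conditions: 2-(triphenylphosphoranylidene)propanal, toluene, 80 °C
Reagents that add atoms: 2-(triphenylphosphoranylidene)propanal, CC(C=O)=P(c1ccccc1)(c1ccccc1)c1ccccc1
Why: Wittig reaction with the stabilised ylide under neutral conditions should give the E-C8=C9 alkene and tolerate the free tertiary alcohol.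

Step 23
Reactants: 33 (2E,4E)-4-[(2S,4R)-4-[(tert-butyldimethylsilyl)oxy]-2-hydroxy-2,6,6-trimethylcyclohexylidene]-2-methylbut-2-enal; 20 diethyl [(2E)-3-methylpent-2-en-4-yn-1-yl]phosphonate
Product: 35 (1S,2E,5R)-5-[(tert-butyldimethylsilyl)oxy]-2-[(2E,4E,6E)-3,7-dimethylnona-2,4,6-trien-8-yn-1-ylidene]-1,3,3-trimethylcyclohexan-1-ol, via lithium phosphonate carbanion 34 (not isolated)
Conditions: LiN(SiMe3)2, 20 (2.2 equiv), THF, −78 °C; then 33, −78 to 0 °C
Reagents that add atoms: none
Why: Horner–Wadsworth–Emmons olefination of the type used in step 14, here with an excess of the lithium carbanion because one equivalent is spent on the tertiary hydroxyl, whose tightly ion-paired lithium alkoxide is a poor nucleophile, should give the E-C10=C11 alkene; the E geometry at C6=C7 rules out oxa-Michael closure of the alkoxide.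

Step 24
Reactants: 35 (1S,2E,5R)-5-[(tert-butyldimethylsilyl)oxy]-2-[(2E,4E,6E)-3,7-dimethylnona-2,4,6-trien-8-yn-1-ylidene]-1,3,3-trimethylcyclohexan-1-ol; 24 tert-butyl{[(1S,4E)-4-[(2E,4E,6E,8E)-9-iodo-3,7-dimethylnona-2,4,6,8-tetraen-1-ylidene]-3,5,5-trimethylcyclohex-2-en-1-yl]oxy}dimethylsilane
Product: 37 3,3'-bis-O-(tert-butyldimethylsilyl) ether of the target triol, via bis-zirconated polyene 36 (not isolated)
Conditions: Cp2Zr(H)Cl (2.3 equiv), THF, rt, dark; then 24, Pd(PPh3)4 (5 mol%), THF, rt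
Reagents that add atoms: none
Why: The first equivalent of the hydride should convert the hydroxyl into a zirconium alkoxide and the second adds syn to the terminal alkyne; zerovalent palladium-catalysed alkenyl–alkenyl coupling of the E-alkenylzirconocene with the E-iodide (Negishi-type, retention at both carbons) forms the central C15–C15' single bond.

Step 25
Reactants: 37 3,3'-bis-O-(tert-butyldimethylsilyl) ether of the target triol
Product: 38 (all-E)-(3R,5S,3'S)-4',5'-didehydro-4,5-dihydro-4,5'-retro-β,β-carotene-3,5,3'-triol (target CNP0269135.1)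
Conditions: Bu4NF, THF, 0 °C to rt, dark
Reagents that add atoms: none
Why: Fluoride-induced cleavage of the two secondary silyl ethers under non-acidic conditions should spare the polyene, the allylic C3' alcohol and the tertiary allylic C5 alcohol.

**Compound list**
1 | 2,2-dimethylpent-4-enal | C=CCC(C)(C)C=O | starting material
2 | 3,3-dimethylhex-5-en-1-yne | C=CCC(C)(C)C#C | intermediate
3 | (3,3-dimethylhex-5-en-1-yn-1-yl)magnesium bromide (not isolated) | C=CCC(C)(C)C#C[Mg]Br | intermediate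
4 | 7,7-diethoxy-4,4-dimethylhept-1-en-5-yne | C=CCC(C)(C)C#CC(OCC)OCC | intermediate
5 | 7,7-diethoxy-4,4-dimethylhept-5-yne-1,2-diol (racemic; not isolated) | OCC(O)CC(C)(C)C#CC(OCC)OCC | intermediate
6 | 6,6-diethoxy-3,3-dimethylhex-4-ynal | O=CCC(C)(C)C#CC(OCC)OCC | intermediate
7 | (4R)-9,9-diethoxy-6,6-dimethylnon-1-en-7-yn-4-yl diisopinocampheylborinate, isopinocampheyl groups from (−)-α-pinene (not isolated) | C=CC[C@@H](OB([C@H]1C[C@H]2C[C@@H]([C@@H]1C)C2(C)C)[C@H]1C[C@H]2C[C@@H]([C@@H]1C)C2(C)C)CC(C)(C)C#CC(OCC)OCC | intermediate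
8 | (4R)-9,9-diethoxy-6,6-dimethylnon-1-en-7-yn-4-ol | C=CC[C@@H](O)CC(C)(C)C#CC(OCC)OCC | intermediate
9 | tert-butyl{[(4R)-9,9-diethoxy-6,6-dimethylnon-1-en-7-yn-4-yl]oxy}dimethylsilane | C=CC[C@@H](O[Si](C)(C)C(C)(C)C)CC(C)(C)C#CC(OCC)OCC | intermediate
10 | (4S)-4-[(tert-butyldimethylsilyl)oxy]-9,9-diethoxy-6,6-dimethylnon-7-yne-1,2-diol (both C2 epimers; not isolated) | OCC(O)C[C@@H](O[Si](C)(C)C(C)(C)C)CC(C)(C)C#CC(OCC)OCC | intermediate
11 | (3S)-3-[(tert-butyldimethylsilyl)oxy]-8,8-diethoxy-5,5-dimethyloct-6-ynal | O=CC[C@@H](O[Si](C)(C)C(C)(C)C)CC(C)(C)C#CC(OCC)OCC | intermediate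
12 | (2E,5S)-5-[(tert-butyldimethylsilyl)oxy]-2-(2,2-diethoxyethylidene)-3,3-dimethylcyclohexan-1-one | O=C1C[C@@H](O[Si](C)(C)C(C)(C)C)CC(C)(C)\C1=C/C(OCC)OCC | intermediate
13 | potassium (3S,6E)-3-[(tert-butyldimethylsilyl)oxy]-6-(2,2-diethoxyethylidene)-5,5-dimethylcyclohex-1-en-1-olate (not isolated) | [K+].[O-]C1=C[C@@H](O[Si](C)(C)C(C)(C)C)CC(C)(C)\C1=C/C(OCC)OCC | intermediate
14 | (3S,6E)-3-[(tert-butyldimethylsilyl)oxy]-6-(2,2-diethoxyethylidene)-5,5-dimethylcyclohex-1-en-1-yl trifluoromethanesulfonate | FC(F)(F)S(=O)(=O)OC1=C[C@@H](O[Si](C)(C)C(C)(C)C)CC(C)(C)\C1=C/C(OCC)OCC | intermediate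
15 | tert-butyl{[(1S,4E)-4-(2,2-diethoxyethylidene)-3,5,5-trimethylcyclohex-2-en-1-yl]oxy}dimethylsilane | CC1=C[C@@H](O[Si](C)(C)C(C)(C)C)CC(C)(C)\C1=C/C(OCC)OCC | intermediate
16 | (2E)-2-[(4S)-4-[(tert-butyldimethylsilyl)oxy]-2,6,6-trimethylcyclohex-2-en-1-ylidene]acetaldehyde | CC1=C[C@@H](O[Si](C)(C)C(C)(C)C)CC(C)(C)\C1=C/C=O | intermediate
17 | (2E,4E)-4-[(4S)-4-[(tert-butyldimethylsilyl)oxy]-2,6,6-trimethylcyclohex-2-en-1-ylidene]-2-methylbut-2-enal | CC1=C[C@@H](O[Si](C)(C)C(C)(C)C)CC(C)(C)\C1=C/C=C(C)/C=O | intermediate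
18 | (2E)-3-methylpent-2-en-4-yn-1-ol | C#C/C(C)=C/CO | starting material
19 | (3E)-5-bromo-3-methylpent-3-en-1-yne | C#C/C(C)=C/CBr | intermediate
20 | diethyl [(2E)-3-methylpent-2-en-4-yn-1-yl]phosphonate | C#C/C(C)=C/CP(=O)(OCC)OCC | intermediate
21 | sodium salt of the α-carbanion of phosphonate 20 (not isolated) | [Na+].C#C/C(C)=C/[CH-]P(=O)(OCC)OCC | intermediate
22 | tert-butyl{[(1S,4E)-4-[(2E,4E,6E)-3,7-dimethylnona-2,4,6-trien-8-yn-1-ylidene]-3,5,5-trimethylcyclohex-2-en-1-yl]oxy}dimethylsilane | CC1=C[C@@H](O[Si](C)(C)C(C)(C)C)CC(C)(C)\C1=C/C=C(C)/C=C/C=C(C)/C#C | intermediate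
23 | (E)-alkenyl(chloro)bis(cyclopentadienyl)zirconium from 22, zirconium on C15' (not isolated) | CC1=C[C@@H](O[Si](C)(C)C(C)(C)C)CC(C)(C)\C1=C/C=C(C)/C=C/C=C(C)/C=C/[Zr](Cl)(C1C=CC=C1)C1C=CC=C1 | intermediate
24 | tert-butyl{[(1S,4E)-4-[(2E,4E,6E,8E)-9-iodo-3,7-dimethylnona-2,4,6,8-tetraen-1-ylidene]-3,5,5-trimethylcyclohex-2-en-1-yl]oxy}dimethylsilane | CC1=C[C@@H](O[Si](C)(C)C(C)(C)C)CC(C)(C)\C1=C/C=C(C)/C=C/C=C(C)/C=C/I | intermediate
25 | (4S)-9,9-diethoxy-6,6-dimethylnon-1-en-7-yn-4-yl diisopinocampheylborinate, isopinocampheyl groups from (+)-α-pinene (not isolated) | C=CC[C@H](OB([C@@H]1C[C@@H]2C[C@H]([C@H]1C)C2(C)C)[C@@H]1C[C@@H]2C[C@H]([C@H]1C)C2(C)C)CC(C)(C)C#CC(OCC)OCC | intermediate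
26 | (4S)-9,9-diethoxy-6,6-dimethylnon-1-en-7-yn-4-ol | C=CC[C@H](O)CC(C)(C)C#CC(OCC)OCC | intermediate
27 | tert-butyl{[(4S)-9,9-diethoxy-6,6-dimethylnon-1-en-7-yn-4-yl]oxy}dimethylsilane | C=CC[C@H](O[Si](C)(C)C(C)(C)C)CC(C)(C)C#CC(OCC)OCC | intermediate
28 | (4R)-4-[(tert-butyldimethylsilyl)oxy]-9,9-diethoxy-6,6-dimethylnon-7-yne-1,2-diol (both C2 epimers; not isolated) | OCC(O)C[C@H](O[Si](C)(C)C(C)(C)C)CC(C)(C)C#CC(OCC)OCC | intermediate
29 | (3R)-3-[(tert-butyldimethylsilyl)oxy]-8,8-diethoxy-5,5-dimethyloct-6-ynal | O=CC[C@H](O[Si](C)(C)C(C)(C)C)CC(C)(C)C#CC(OCC)OCC | intermediate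
30 | (2E,5R)-5-[(tert-butyldimethylsilyl)oxy]-2-(2,2-diethoxyethylidene)-3,3-dimethylcyclohexan-1-one | CCOC(OCC)/C=C1\C(C)(C)C[C@@H](O[Si](C)(C)C(C)(C)C)CC1=O | intermediate
31 | (1S,2E,5R)-5-[(tert-butyldimethylsilyl)oxy]-2-(2,2-diethoxyethylidene)-1,3,3-trimethylcyclohexan-1-ol | CCOC(OCC)/C=C1\C(C)(C)C[C@@H](O[Si](C)(C)C(C)(C)C)C[C@]1(C)O | intermediate
32 | (2E)-2-[(2S,4R)-4-[(tert-butyldimethylsilyl)oxy]-2-hydroxy-2,6,6-trimethylcyclohexylidene]acetaldehyde | O=C/C=C1\C(C)(C)C[C@@H](O[Si](C)(C)C(C)(C)C)C[C@]1(C)O | intermediate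
33 | (2E,4E)-4-[(2S,4R)-4-[(tert-butyldimethylsilyl)oxy]-2-hydroxy-2,6,6-trimethylcyclohexylidene]-2-methylbut-2-enal | O=C/C(C)=C/C=C1\C(C)(C)C[C@@H](O[Si](C)(C)C(C)(C)C)C[C@]1(C)O | intermediate
34 | lithium salt of the α-carbanion of phosphonate 20 (not isolated) | [Li+].C#C/C(C)=C/[CH-]P(=O)(OCC)OCC | intermediate
35 | (1S,2E,5R)-5-[(tert-butyldimethylsilyl)oxy]-2-[(2E,4E,6E)-3,7-dimethylnona-2,4,6-trien-8-yn-1-ylidene]-1,3,3-trimethylcyclohexan-1-ol | C#C/C(C)=C/C=C/C(C)=C/C=C1\C(C)(C)C[C@@H](O[Si](C)(C)C(C)(C)C)C[C@]1(C)O | intermediate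
36 | bis-zirconated form of 35: chlorobis(cyclopentadienyl)zirconium on the C5 oxygen and (E) on C15 (not isolated) | Cl[Zr](C1C=CC=C1)(C1C=CC=C1)/C=C/C(C)=C/C=C/C(C)=C/C=C1\C(C)(C)C[C@@H](O[Si](C)(C)C(C)(C)C)C[C@]1(C)O[Zr](Cl)(C1C=CC=C1)C1C=CC=C1 | intermediate
37 | 3,3'-bis-O-(tert-butyldimethylsilyl) ether of the target triol | CC1=C[C@@H](O[Si](C)(C)C(C)(C)C)CC(C)(C)\C1=C/C=C(C)/C=C/C=C(C)/C=C/C=C/C(C)=C/C=C/C(C)=C/C=C1\C(C)(C)C[C@@H](O[Si](C)(C)C(C)(C)C)C[C@]1(C)O | intermediate
38 | (all-E)-(3R,5S,3'S)-4',5'-didehydro-4,5-dihydro-4,5'-retro-β,β-carotene-3,5,3'-triol (CNP0269135.1) | CC1=C[C@@H](O)CC(C)(C)\C1=C/C=C(C)/C=C/C=C(C)/C=C/C=C/C(C)=C/C=C/C(C)=C/C=C1\C(C)(C)C[C@@H](O)C[C@]1(C)O | target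

**Step count**
Total steps: 25. Longest linear sequence: 15 steps (steps 1–11, 14, 15, 24, 25); the ring B branch (steps 1–3, 16–25) has 13.

**Steps most likely to fail, with fallbacks**

Step 19 (the same reaction is run first on the antipode in step 7). The acyl rhodium hydride may lose CO instead of adding to the hindered tert-alkyl alkyne, or reversible Rh–H addition may erode the E geometry. Fallback: from alkynal 29, Ni(cod)2/PBu3-catalysed reductive cyclisation with Et3SiH (oxanickelacycle, syn delivery of H and C5 to the alkyne, so the same 6E geometry) gives the triethylsilyl ether of the ring allylic alcohol F1. Pyridinium p-toluenesulfonate in EtOH removes the triethylsilyl group in the presence of the secondary TBS ether (the acetal exchanges only with its own alcohol) to give the allylic alcohol F2. Dess–Martin periodinane with NaHCO3 oxidises the allylic alcohol F2 to ketone 30, where the route is rejoined; the configuration of the transient carbinol is of no consequence.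

Step 24. The alkenylzirconocene may be protonated before transmetalation, and the polyenyl iodide may isomerise or decompose during the coupling. Fallback: from polyenyne 35 and iodide 24, Sonogashira coupling (Pd(PPh3)4, CuI, i-Pr2NH, THF, rt) gives the 14,15-didehydro compound F6. Zinc activated with Cu(OAc)2 and AgNO3 in MeOH/H2O reduces the triple bond to the (14Z)-alkene F7. Thermal Z-to-E equilibration of this unhindered disubstituted central bond (heptane, 80 °C, dark) gives 37.

Step 20. Facial selectivity may be poor, or the reagent may enolise the ketone with loss of the β-silyloxy group. Fallback: from ketone 30, KN(SiMe3)2/PhNTf2 gives the dienyl triflate F3, and Fe(acac)3/MeMgBr gives the methyl diene F4 (the antipode of 15). m-Chloroperbenzoic acid with NaHCO3 epoxidises the ring C4=C5 bond anti to the allylic silyloxy group to give the epoxide F5. LiAlH4 in THF opens the epoxide F5 at the secondary carbon C4 (trans-diaxial opening), which leaves the oxygen on C5 trans to the C3 oxygen and gives 31.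

Further compounds
F1 | step 19 | triethylsilyl ether of F2 (both epimers at the new carbinol carbon; silyloxy centre as in 29) | CCOC(OCC)/C=C1\C(C)(C)C[C@@H](O[Si](C)(C)C(C)(C)C)CC1O[Si](CC)(CC)CC
F2 | step 19 | (2E)-5-[(tert-butyldimethylsilyl)oxy]-2-(2,2-diethoxyethylidene)-3,3-dimethylcyclohexan-1-ol (both carbinol epimers; silyloxy centre as in 29) | CCOC(OCC)/C=C1\C(C)(C)C[C@@H](O[Si](C)(C)C(C)(C)C)CC1O
F3 | step 20 | (3R,6E)-3-[(tert-butyldimethylsilyl)oxy]-6-(2,2-diethoxyethylidene)-5,5-dimethylcyclohex-1-en-1-yl trifluoromethanesulfonate | CCOC(OCC)/C=C1\C(C)(C)C[C@@H](O[Si](C)(C)C(C)(C)C)C=C1OS(=O)(=O)C(F)(F)F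
F4 | step 20 | tert-butyl{[(1R,4E)-4-(2,2-diethoxyethylidene)-3,5,5-trimethylcyclohex-2-en-1-yl]oxy}dimethylsilane | CCOC(OCC)/C=C1\C(C)(C)C[C@@H](O[Si](C)(C)C(C)(C)C)C=C1C
F5 | step 20 | C4–C5 epoxide of F4 with the oxirane oxygen trans to the C3 silyloxy group | CCOC(OCC)/C=C1\C(C)(C)C[C@@H](O[Si](C)(C)C(C)(C)C)[C@H]2[C@]1(C)O2
F6 | step 24 | 14,15-didehydro analogue of 37 | CC1=C[C@@H](O[Si](C)(C)C(C)(C)C)CC(C)(C)\C1=C/C=C(C)/C=C/C=C(C)/C=C/C#C/C(C)=C/C=C/C(C)=C/C=C1\C(C)(C)C[C@@H](O[Si](C)(C)C(C)(C)C)C[C@]1(C)O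
F7 | step 24 | (14Z)-isomer of 37 | CC1=C[C@@H](O[Si](C)(C)C(C)(C)C)CC(C)(C)\C1=C/C=C(C)/C=C/C=C(C)/C=C/C=C\C(C)=C\C=C\C(C)=C\C=C1/C(C)(C)C[C@@H](O[Si](C)(C)C(C)(C)C)C[C@]1(C)O
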